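**Retrosynthetic overview**
1. The heptane chain is numbered from C1 (benzylic, on catechol ring A) to C7 (benzylic, on 4-hydroxyphenyl ring B). Target 13 comes from tetrabenzyl compound 12 by one hydrogenolysis that removes four benzyl groups and an extra C7–O bond.
2. 12 is cut at C3–C4, at C5–H and at O3–acetyl into three carbonyl compounds: methyl ketone 4 (C4–C7, ring B), aldehyde 7 (C1–C3, ring A) and acetaldehyde 8. They are joined in one flask by a boron aldol addition followed by a Tishchenko hydride shift.
3. Enabling feature: in the anti array C3(OAc)–C4H2–C5(OH) the ester sits on the oxygen of a former aldehyde carbon and the free hydroxyl on a former ketone carbon, which is the exact imprint of an aldol–Tishchenko sequence. C7 is benzylic to the donor-substituted ring B, so it can carry a sacrificial benzyloxy stereocentre that steers C3 (1,5-anti) and is erased at the end.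
4. 4 comes from 4-(benzyloxy)benzaldehyde 1 (allylboration, benzylation, Wacker oxidation). 7 comes from dihydrocaffeic acid 5 (perbenzylation, partial reduction).
5. No ring is formed in the route: rings A and B are bought with 5 and 1.

Key step: step 6

Assumption: "(−)-Ipc2B(allyl)" denotes the reagent made from (+)-α-pinene, the antipode that converts aryl aldehydes into (S)-1-arylbut-3-en-1-ols.

Step 1
Reactants: 1 4-(benzyloxy)benzaldehyde
Product: 2 (S)-1-[4-(benzyloxy)phenyl]but-3-en-1-ol
Conditions: (−)-Ipc2B(allyl), Et2O, −78 °C; then NaOH aq, 30% H2O2, 0 °C → rt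
Reagents that add atoms: (−)-B-allyldiisopinocampheylborane C=CCB([C@@H]1C[C@@H]2C[C@H]([C@H]1C)C2(C)C)[C@@H]1C[C@@H]2C[C@H]([C@H]1C)C2(C)C
Why: Brown asymmetric allylboration, in which a closed chair transition state and the isopinocampheyl groups derived from (+)-α-pinene expose the Si face of the aryl aldehyde, should set C7 as S.

Step 2
Reactants: 2 (S)-1-[4-(benzyloxy)phenyl]but-3-en-1-ol
Product: 3 (S)-1-(benzyloxy)-4-[1-(benzyloxy)but-3-en-1-yl]benzene
Conditions: NaH, BnBr, Bu4NI (cat.), THF, 0 °C → rt
Reagents that add atoms: benzyl bromide BrCc1ccccc1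
Why: Williamson ether synthesis on the sodium alkoxide leaves the C7–O bond untouched, so the configuration is kept and the β-alkoxy group needed for the later 1,5-induction is installed.

Step 3
Reactants: 3 (S)-1-(benzyloxy)-4-[1-(benzyloxy)but-3-en-1-yl]benzene
Product: 4 (S)-4-(benzyloxy)-4-[4-(benzyloxy)phenyl]butan-2-one
Conditions: PdCl2 (10 mol %), Cu(OAc)2 (20 mol %), O2 (1 atm), DMA–H2O 7:1, rt
Reagents that add atoms: water O
Why: Wacker–Tsuji oxidation (Markovnikov hydroxypalladation of the terminal alkene, then β-hydride elimination) gives the methyl ketone, and the Cu(OAc)2 variant keeps the medium nearly neutral so that the acid-labile C7 benzylic ether and its stereocentre should survive.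

Step 4
Reactants: 5 3-(3,4-dihydroxyphenyl)propanoic acid (dihydrocaffeic acid)
Product: 6 benzyl 3-[3,4-bis(benzyloxy)phenyl]propanoate
Conditions: BnBr (3.5 equiv), K2CO3, DMF, 60 °C
Reagents that add atoms: benzyl bromide BrCc1ccccc1
Why: Threefold O-alkylation (Williamson ether synthesis at both phenols, carboxylate alkylation at the acid) masks every acidic proton in one operation with groups that later reductive steps remove.

Step 5
Reactants: 6 benzyl 3-[3,4-bis(benzyloxy)phenyl]propanoate
Product: 7 3-[3,4-bis(benzyloxy)phenyl]propanal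
Conditions: i-Bu2AlH (1.05 equiv), CH2Cl2, −78 °C; potassium sodium tartrate aq
Reagents that add atoms: none
Why: In this partial ester reduction with i-Bu2AlH the tetrahedral aluminium hemiacetal is stable at −78 °C and collapses to the aldehyde only on work-up, so over-reduction should be limited, and the aryl benzyl ethers are inert.

Step 6
Reactants: 4 (S)-4-(benzyloxy)-4-[4-(benzyloxy)phenyl]butan-2-one, 7 3-[3,4-bis(benzyloxy)phenyl]propanal, 8 acetaldehyde
Product: 12 (3R,5S,7S)-7-(benzyloxy)-7-[4-(benzyloxy)phenyl]-1-[3,4-bis(benzyloxy)phenyl]-5-hydroxyheptan-3-yl acetate, via enol borinate 9 (not isolated), via boron aldolate 10 (not isolated), via O5-borinate 11 (not isolated)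
Conditions: 4 (1.15 equiv), c-Hex2BCl (1.1 equiv), Et3N, Et2O, 0 °C, filter cannula (removes Et3N·HCl); 7 (1.0 equiv), −78 → −20 °C; 8 (10 equiv), SmI2 (0.3 equiv, THF), −10 °C; MeOH, pH 7 buffer, 0 °C
Reagents that add atoms: dicyclohexylboron chloride ClB(C1CCCCC1)C1CCCCC1 (its boron group sits only in 9, 10 and 11 and leaves at work-up)
Why: Proposed new method: c-Hex2BCl/Et3N enolises 4 only at its methyl carbon C4, and enol borinate 9 adds to aldehyde 7 through a cyclic boron-bridged transition state, which forms the C3–C4 bond (10). A catalytic trivalent samarium alkoxide (formed from SmI2 and 8) is then expected to exchange with boron at O3, the samarium aldolate adds to 8, the hemiacetal hands its C–H hydride to the C5 ketone within a samarium-bridged chair-like six-membered transition state and leaves the acetyl group on O3, and the new O5 alkoxide takes the boron group of the next molecule of 10 (giving 11), which returns samarium to the cycle. The closest known reaction types are the 1,5-anti boron aldol addition of β-alkoxy methyl ketones, the Evans–Tishchenko reduction of isolated β-hydroxy ketones and the lithium or samarium aldol–Tishchenko cascade, whereas a Tishchenko stage run directly on a dialkylboron aldolate with a second, different aldehyde has not been shown. No ring of the product is closed; C3 (R) is set by the C7 benzyloxy stereocentre through 1,5-anti induction (formyl C–H···O contact to the ether oxygen in the boat-like aldol transition state), C5 is set by C3 because the hydride can only arrive from the tethered hemiacetal on the face that gives the 1,3-anti array, and since C7 is still present any C3 or C5 epimer is a diastereomer of 12 that chromatography can remove. The step needs chemoselection among three carbonyl partners and one defined ester position, and both are secured by the order of addition (7 is consumed before 8 enters), by the boron-capped medium that holds neither free enolate nor free alkoxide (no retro-aldol, no acetyl shift from O3 to O5) and by the intramolecular hydride path.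

Step 7
Reactants: 12 (3R,5S,7S)-7-(benzyloxy)-7-[4-(benzyloxy)phenyl]-1-[3,4-bis(benzyloxy)phenyl]-5-hydroxyheptan-3-yl acetate
Product: 13 (3R,5R)-1-(3,4-dihydroxyphenyl)-5-hydroxy-7-(4-hydroxyphenyl)heptan-3-yl acetate
Conditions: H2 (1 atm), Pd(OH)2/C, EtOAc–EtOH 1:1, AcOH (cat.), rt
Reagents that add atoms: none
Why: Catalytic hydrogenolysis of benzylic C–O bonds cleaves the three aryl benzyl ethers and, because C7 is benzylic to an oxygen-donor ring, both C–O bonds of the C7 ether, so the sacrificial stereocentre becomes CH2 while the non-benzylic C3 acetate and C5 carbinol keep their configuration (the C5 descriptor changes from S to R only through the priority rules).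

**Compound list**
1 | 4-(benzyloxy)benzaldehyde | O=Cc1ccc(OCc2ccccc2)cc1 | starting material
2 | (S)-1-[4-(benzyloxy)phenyl]but-3-en-1-ol | C=CC[C@H](O)c1ccc(OCc2ccccc2)cc1 | intermediate
3 | (S)-1-(benzyloxy)-4-[1-(benzyloxy)but-3-en-1-yl]benzene | C=CC[C@H](OCc1ccccc1)c1ccc(OCc2ccccc2)cc1 | intermediate
4 | (S)-4-(benzyloxy)-4-[4-(benzyloxy)phenyl]butan-2-one | CC(=O)C[C@H](OCc1ccccc1)c1ccc(OCc2ccccc2)cc1 | intermediate
5 | 3-(3,4-dihydroxyphenyl)propanoic acid | OC(=O)CCc1ccc(O)c(O)c1 | starting material
6 | benzyl 3-[3,4-bis(benzyloxy)phenyl]propanoate | O=C(CCc1ccc(OCc2ccccc2)c(OCc2ccccc2)c1)OCc1ccccc1 | intermediate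
7 | 3-[3,4-bis(benzyloxy)phenyl]propanal | O=CCCc1ccc(OCc2ccccc2)c(OCc2ccccc2)c1 | intermediate
8 | acetaldehyde | CC=O | starting material
9 | dicyclohexylboron enolate of 4, (S)-4-(benzyloxy)-4-[4-(benzyloxy)phenyl]but-1-en-2-yl dicyclohexylborinate | C=C(OB(C1CCCCC1)C1CCCCC1)C[C@H](OCc1ccccc1)c1ccc(OCc2ccccc2)cc1 | intermediate
10 | O3-dicyclohexylboron aldolate of (3R,7S)-7-(benzyloxy)-7-[4-(benzyloxy)phenyl]-1-[3,4-bis(benzyloxy)phenyl]-3-hydroxyheptan-5-one | B(C1CCCCC1)(C1CCCCC1)O[C@H](CCc1ccc(OCc2ccccc2)c(OCc2ccccc2)c1)CC(=O)C[C@H](OCc1ccccc1)c1ccc(OCc2ccccc2)cc1 | intermediate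
11 | O5-dicyclohexylborinate of 12 | CC(=O)O[C@H](CCc1ccc(OCc2ccccc2)c(OCc2ccccc2)c1)C[C@H](OB(C1CCCCC1)C1CCCCC1)C[C@H](OCc1ccccc1)c1ccc(OCc2ccccc2)cc1 | intermediate
12 | (3R,5S,7S)-7-(benzyloxy)-7-[4-(benzyloxy)phenyl]-1-[3,4-bis(benzyloxy)phenyl]-5-hydroxyheptan-3-yl acetate | CC(=O)O[C@H](CCc1ccc(OCc2ccccc2)c(OCc2ccccc2)c1)C[C@H](O)C[C@H](OCc1ccccc1)c1ccc(OCc2ccccc2)cc1 | intermediate
13 | (3R,5R)-1-(3,4-dihydroxyphenyl)-5-hydroxy-7-(4-hydroxyphenyl)heptan-3-yl acetate | CC(=O)O[C@H](CCc1ccc(O)c(O)c1)C[C@H](O)CCc1ccc(O)cc1 | target

Total step count: 7. Longest linear sequence: 5 steps (1, 2, 3, 6, 7).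

**Steps most likely to fail**

Step 6. The alkoxide exchange between boron and samarium may be too slow for the hydride shift to start. Alternatively, the trivalent samarium alkoxide may be lost by protonation through residual ammonium salt. The fallback sets out from 4 and 7 and returns at 12.
- The boron aldol addition is run in the established way (c-Hex2BCl, Et3N, Et2O; 7, −78 → −20 °C) and boron aldolate 10 is cleaved oxidatively (MeOH, pH 7 buffer, H2O2).
- The free β-hydroxy ketone (3R,7S)-7-(benzyloxy)-7-[4-(benzyloxy)phenyl]-1-[3,4-bis(benzyloxy)phenyl]-3-hydroxyheptan-5-one F1 is purified, which also allows removal of the minor C3 epimer.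
- F1 is then submitted as an isolated alcohol to the classical Evans–Tishchenko reduction with 8 (SmI2 cat., THF, −10 °C) to give 12.

Step 7. Cleavage of the C7–O bond may stall at the benzylic alcohol stage, or the acetyl group may drift from O3 to O5 during a prolonged run in protic, slightly acidic medium. The fallback sets out from 12 and returns at 13.
- The C7–O bond is removed first by ionic reduction (Et3SiH, BF3·OEt2, CH2Cl2, −78 °C). The donor-stabilised C7 benzylic cation is trapped by hydride to give (3R,5R)-7-[4-(benzyloxy)phenyl]-1-[3,4-bis(benzyloxy)phenyl]-5-hydroxyheptan-3-yl acetate F2.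
- Only aryl benzyl ethers then remain, and a short neutral hydrogenolysis (H2, Pd/C, EtOAc, rt) should give 13.

Step 3. Benzyl alcohol may be lost from the β-alkoxy ketone by elimination towards the aryl-conjugated enone, or attack at the terminal carbon may lead to the aldehyde. The fallback sets out from 3 and returns at 4.
- Radical Markovnikov hydration under neutral conditions (Mukaiyama hydration, Co(acac)2, PhSiH3, O2, i-PrOH) gives (4S)-4-(benzyloxy)-4-[4-(benzyloxy)phenyl]butan-2-ol F3 as both epimers at the new carbinol carbon.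
- A NaHCO3-buffered Dess–Martin oxidation converges both epimers on 4.

**Further compounds**
F1 | step 6 | (3R,7S)-7-(benzyloxy)-7-[4-(benzyloxy)phenyl]-1-[3,4-bis(benzyloxy)phenyl]-3-hydroxyheptan-5-one | O[C@H](CCc1ccc(OCc2ccccc2)c(OCc2ccccc2)c1)CC(=O)C[C@H](OCc1ccccc1)c1ccc(OCc2ccccc2)cc1
F2 | step 7 | (3R,5R)-7-[4-(benzyloxy)phenyl]-1-[3,4-bis(benzyloxy)phenyl]-5-hydroxyheptan-3-yl acetate | CC(=O)O[C@H](CCc1ccc(OCc2ccccc2)c(OCc2ccccc2)c1)C[C@H](O)CCc1ccc(OCc2ccccc2)cc1
F3 | step 3 | (4S)-4-(benzyloxy)-4-[4-(benzyloxy)phenyl]butan-2-ol (both C2 epimers) | CC(O)C[C@H](OCc1ccccc1)c1ccc(OCc2ccccc2)cc1
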